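The pitfall in this pair is to chase the falling links: in the noon and dusk runs the rings stay flat from the first reading while the links drain towards the isomer of the product, so you should expect that drain to take the same fraction from oak and maple, and look for the gap between them in the rings.

in all of them: first end groups 0.11 M
- noon: second end groups 0.69 equiv; temperature 20 °C; run made earlier
- dusk: second end groups 2.9 equiv; temperature 31 °C; run made earlier
- oak: second end groups 1.00 equiv; temperature 25 °C; time 2.0 min
- maple: second end groups 4.00 equiv; temperature 25 °C; time 2.0 min

- noon (time / s: links / %, rings / %): 10.0: 29.0, 36.5; 20.0: 25.4, 35.8; 50.0: 17.7, 35.5; 120: 8.4, 35.1
- dusk (time / s: links / %, rings / %): 30.0: 30.8, 15.1; 60.0: 20.4, 14.8; 90.0: 17.3, 14.1; 120: 17.3, 14.7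

(each reading ± 1 percentage point)

- the flask that ends with the higher share of links in all that became links or rings or isomer of the product, or "neither" when 2 percentage points or less lies between them (oak / maple / neither)
- share of links in all that became links or rings or isomer of the product, oak
- share of links in all that became links or rings or isomer of the product, maple

- the numbers in the tables scatter with a standard deviation of 1 percentage point

I take links to form at a rate proportional to both end groups, and rings at a rate proportional to the first end groups whatever the second end groups stand at, as long as some remain. In dusk the second end groups sink by one equivalent from 2.9 equiv, so the rings are a small correction, and with the middle value 2.40 equivalents their mean share 14.7% gives a break-even of 0.413 equivalents at 31 °C.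

In noon the second end groups are the limiting reagent, and summing the competition down to zero makes the rings the break-even times the logarithm of one plus charge over break-even. The dusk value put into this gives 40.6% against a mean reading of 35.7%; I take the break-even to differ between the two temperatures, which makes it the weak link of my chain, and one step down the slope of that rule reforges the noon value to 0.277.

Between the two runs, at 25 °C, the break-even, a selectivity factor in equivalents, meaning the amount of second end groups per first end group at which links and rings form equally fast, is 0.339. That gives rings of 46.6% in oak and 8.83% in maple. The last two dusk readings put links at 20.3% of what is not rings, a reading at 31 °C that I carry unchanged to 25 °C, so I commit to 10.8% for oak and 18.5% for maple, a factor of 1.71 that does not depend on that reading as long as oak and maple share it.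

The forecast says maple, with 12% for oak (9.5% to 14.5%) and 20% for maple (16.5% to 23.5%), a little above my figures, taking the relaxation as “nearly equilibrated by 120 s”.

The flask gives 9.41% for oak and 16.1% for maple, so maple ends higher, by a factor of 1.71, under this scheme:

    first end groups + second end groups → links (k = 29.0 /M/s, Ea = 48.0 kJ/mol)
    first end groups + second end groups → rings, rate k2*[first end groups] as long as [second end groups] is above zero (k = 1.10 /s, Ea = 71.0 kJ/mol)
    links ⇌ isomer of the product (K = 6.00, k = 0.0230 /s, Ea = 74.0 kJ/mol, ΔH = −52.0 kJ/mol)
    (constants at 25 °C)

At the end oak holds 46.9% rings and maple 9.02%, in percent of the first end groups charged. The break-even has c(first end groups) under its fraction, so a neighbouring flask with oak's recipe at 0.028 M has a break-even of 1.33 equivalents, and the rule gives 74.6% rings, where that flask holds 74.9%.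

The data were computed with constants of no real substance; scatter was added.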